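## Retrosynthetic overview

1. The target comes from Pd/C debenzylation of bis-benzyl lariciresinol **20**. **20** comes from acid cyclodehydration of triol **19**: the C9′-OH closes the tetrahydrofuran onto the C7 benzylic cation and sets C7 (aryl trans to the two cis CH2 groups).
2. **19** comes from LiAlH4 reduction of trans-lactone **18**. **18** is the late coupling of lactone enolate **10** (26 heavy atoms) with benzyl bromide **17** (20 heavy atoms), anti to the C8 substituent, which sets C8′.
3. Lactone **10** comes from the Sharpless (2S,3S)-epoxy alcohol acetate **9** by 5-exo epoxide opening by the ester enolate, with inversion at C2, which sets C8 and closes the γ-lactone. The epoxy alcohol comes from a Heck cinnamate made from 4-bromophenol.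
4. Bromide **17** is built independently from p-cresol through syringaldehyde, so the two fragments share no intermediates.
5. Rings are formed in this order: γ-lactone (Step 8), then tetrahydrofuran (Step 17).

Assumption: the SMILES is the natural lariciresinol series (7S,8R,8′R), and Ar = 4-(benzyloxy)-3,5-dimethoxyphenyl.

## Route

**Step 1**
Reactants: **1** 4-bromophenol
Product: **2** 2,4,6-tribromophenol
Conditions: Br2 (2.1 equiv), AcOH, rt
Reagents that add atoms: bromine, BrBr
Why: Electrophilic aromatic bromination; the phenol OH directs to both free ortho positions (para is blocked).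

**Step 2**
Reactants: **2**
Product: **3** 4-bromo-2,6-dimethoxyphenol
Conditions: NaOMe (6 equiv), CuI (10 mol %), MeOH/DMF, 100 °C, sealed tube; then aq. HCl
Reagents that add atoms: sodium methoxide, C[O-].[Na+]
Why: Cu(I)-catalysed Ullmann-type methoxylation; the phenoxide-activated ortho bromides are displaced in preference to the para bromide, which is kept for the Heck step.

**Step 3**
Reactants: **3**
Product: **4** 2-(benzyloxy)-5-bromo-1,3-dimethoxybenzene
Conditions: BnBr (1.2 equiv), K2CO3, DMF, 60 °C
Reagents that add atoms: benzyl bromide, BrCc1ccccc1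
Why: Williamson O-benzylation masks the phenol for the enolate and hydride steps.

**Step 4**
Reactants: **4**; **5** methyl acrylate
Product: **6** methyl (E)-3-[4-(benzyloxy)-3,5-dimethoxyphenyl]acrylate
Conditions: Pd(OAc)2 (3 mol %), P(o-tol)3 (6 mol %), Et3N, DMF, 100–120 °C
Reagents that add atoms: none
Why: Mizoroki–Heck coupling; syn-carbopalladation then β-hydride elimination gives the E-cinnamate.

**Step 5**
Reactants: **6**
Product: **7** (E)-3-[4-(benzyloxy)-3,5-dimethoxyphenyl]prop-2-en-1-ol
Conditions: DIBAL-H (2.5 equiv), CH2Cl2, −78 → 0 °C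
Reagents that add atoms: none
Why: Ester-to-allylic alcohol reduction by hydride delivery; the alkene and benzyl ether are untouched.

**Step 6**
Reactants: **7**
Product: **8** [(2S,3S)-3-Ar-oxiran-2-yl]methanol
Conditions: Ti(OiPr)4 (10 mol %), L-(+)-DET (12 mol %), TBHP (2 equiv), 3 Å MS, CH2Cl2, −20 °C; NaOH/brine work-up, Et3N-buffered silica
Reagents that add atoms: tert-butyl hydroperoxide, CC(C)(C)OO
Why: Sharpless asymmetric epoxidation; L-(+)-DET gives the (2S,3S) trans-epoxide of the E-allylic alcohol, which fixes the absolute configuration carried to C8.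

**Step 7**
Reactants: **8**
Product: **9** [(2S,3S)-3-Ar-oxiran-2-yl]methyl acetate
Conditions: Ac2O (1.5 equiv), Et3N, DMAP (cat.), CH2Cl2, 0 °C
Reagents that add atoms: acetic anhydride, CC(=O)OC(C)=O
Why: O-Acylation installs the enolisable tether on the C9 oxygen; no stereocentre is touched.

**Step 8**
Reactants: **9**
Product: **10** (R)-4-[(R)-Ar(hydroxy)methyl]oxolan-2-one
Conditions: LiHMDS (2.2 equiv), THF, −78 → −20 °C; then AcOH quench at −78 °C
Reagents that add atoms: none
Why: Intramolecular ester-enolate opening of the epoxide is 5-exo at C2 (preferred over 6-endo at the benzylic C3) and proceeds with inversion, converting the (2S) carbon into C8 (R) and forming the lactone ring; C3 keeps its configuration as the C7 carbinol.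

**Step 9**
Reactants: **11** p-cresol
Product: **12** 4-hydroxybenzaldehyde
Conditions: O2 (5 bar), CoCl2 (1 mol %), NaOH (4 equiv), MeOH, 60 °C; then aq. HCl
Reagents that add atoms: dioxygen, O=O
Why: Cobalt-catalysed aerobic benzylic oxidation of the phenoxide via the p-quinone methide gives the aldehyde.

**Step 10**
Reactants: **12**
Product: **13** 3,5-dibromo-4-hydroxybenzaldehyde
Conditions: Br2 (2.1 equiv), AcOH, rt
Reagents that add atoms: bromine, BrBr
Why: Electrophilic bromination at both positions ortho to the phenol OH.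

**Step 11**
Reactants: **13**
Product: **14** 4-hydroxy-3,5-dimethoxybenzaldehyde (syringaldehyde)
Conditions: NaOMe (5 equiv), CuCl (10 mol %), MeOH/DMF, 100 °C; then aq. HCl
Reagents that add atoms: sodium methoxide, C[O-].[Na+]
Why: Cu-catalysed Ullmann methoxylation of the two aryl bromides; the phenoxide protects the aldehyde from methoxide.

**Step 12**
Reactants: **14**
Product: **15** 4-(benzyloxy)-3,5-dimethoxybenzaldehyde
Conditions: BnBr (1.2 equiv), K2CO3, DMF, 60 °C
Reagents that add atoms: benzyl bromide, BrCc1ccccc1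
Why: Williamson O-benzylation of the phenol.

**Step 13**
Reactants: **15**
Product: **16** [4-(benzyloxy)-3,5-dimethoxyphenyl]methanol
Conditions: NaBH4 (1.5 equiv), MeOH/THF, 0 °C
Reagents that add atoms: none
Why: Chemoselective hydride reduction of the aldehyde.

**Step 14**
Reactants: **16**
Product: **17** 2-(benzyloxy)-5-(bromomethyl)-1,3-dimethoxybenzene
Conditions: PBr3 (0.4 equiv), Et2O, 0 °C, 30 min; use crude at once
Reagents that add atoms: phosphorus tribromide, BrP(Br)Br
Why: SN2 conversion of the benzylic alcohol to the bromide; the electron-rich benzyl bromide is labile, so it is used immediately.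

**Step 15 (key fragment coupling)**
Reactants: **10**; **17**
Product: **18** (3R,4R)-3-[4-(benzyloxy)-3,5-dimethoxybenzyl]-4-{(R)-Ar(hydroxy)methyl}oxolan-2-one
Conditions: LiHMDS (2.1 equiv), THF, −78 °C, 30 min; then **17** (1.2 equiv), DMPU, −78 → −40 °C
Reagents that add atoms: none
Why: Dianion (lithium alkoxide plus lactone enolate) alkylation; the benzyl bromide approaches anti to the C4 carbinol substituent, giving the 3,4-trans lactone (8′R), while the enolate ties up the carbonyl so the alkoxide does not translactonise.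

**Step 16**
Reactants: **18**
Product: **19** (2R,3R)-2-[4-(benzyloxy)-3,5-dimethoxybenzyl]-3-{(R)-Ar(hydroxy)methyl}butane-1,4-diol
Conditions: LiAlH4 (3 equiv), THF, 0 °C → rt; Fieser work-up
Reagents that add atoms: none
Why: Hydride reduction of the lactone to the 1,4-diol; the benzyl ethers and the C8/C8′ stereocentres are untouched.

**Step 17**
Reactants: **19**
Product: **20** (2S,3R,4R)-2-Ar-4-[4-(benzyloxy)-3,5-dimethoxybenzyl]-3-(hydroxymethyl)tetrahydrofuran
Conditions: p-TsOH·H2O (5 mol %), CH2Cl2, 0 °C, 30 min; quench with Et3N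
Reagents that add atoms: none
Why: Acid-catalysed cyclodehydration through the p-alkoxybenzylic cation, in which the C9′-OH closes the five-membered ring (the C9-OH would give an oxetane) and C7 is set with aryl trans to the cis C8/C8′ CH2 groups (7S); C8 and C8′ are not involved.

**Step 18**
Reactants: **20**
Product: **21** (+)-(7S,8R,8′R)-5,5′-dimethoxylariciresinol
Conditions: H2 (1 atm), 10% Pd/C (neutral), EtOAc/EtOH 1:1, rt, monitored by TLC
Reagents that add atoms: none
Why: Hydrogenolysis of the two aryl benzyl ethers releases the free syringyl phenols, and no stereocentre is affected.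

## Compound list

1 | 4-bromophenol | Oc1ccc(Br)cc1 | starting material
2 | 2,4,6-tribromophenol | Oc1c(Br)cc(Br)cc1Br | intermediate
3 | 4-bromo-2,6-dimethoxyphenol | COc1cc(Br)cc(OC)c1O | intermediate
4 | 2-(benzyloxy)-5-bromo-1,3-dimethoxybenzene | COc1cc(Br)cc(OC)c1OCc1ccccc1 | intermediate
5 | methyl acrylate | C=CC(=O)OC | starting material
6 | methyl (E)-3-[4-(benzyloxy)-3,5-dimethoxyphenyl]acrylate | COC(=O)/C=C/c1cc(OC)c(OCc2ccccc2)c(OC)c1 | intermediate
7 | (E)-3-[4-(benzyloxy)-3,5-dimethoxyphenyl]prop-2-en-1-ol | OC/C=C/c1cc(OC)c(OCc2ccccc2)c(OC)c1 | intermediate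
8 | [(2S,3S)-3-Ar-oxiran-2-yl]methanol | OC[C@@H]1O[C@H]1c1cc(OC)c(OCc2ccccc2)c(OC)c1 | intermediate
9 | [(2S,3S)-3-Ar-oxiran-2-yl]methyl acetate | CC(=O)OC[C@@H]1O[C@H]1c1cc(OC)c(OCc2ccccc2)c(OC)c1 | intermediate
10 | (R)-4-[(R)-Ar(hydroxy)methyl]oxolan-2-one | O=C1C[C@@H]([C@@H](O)c2cc(OC)c(OCc3ccccc3)c(OC)c2)CO1 | intermediate
11 | p-cresol (4-methylphenol) | Cc1ccc(O)cc1 | starting material
12 | 4-hydroxybenzaldehyde | O=Cc1ccc(O)cc1 | intermediate
13 | 3,5-dibromo-4-hydroxybenzaldehyde | O=Cc1cc(Br)c(O)c(Br)c1 | intermediate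
14 | syringaldehyde (4-hydroxy-3,5-dimethoxybenzaldehyde) | COc1cc(C=O)cc(OC)c1O | intermediate
15 | 4-(benzyloxy)-3,5-dimethoxybenzaldehyde | COc1cc(C=O)cc(OC)c1OCc1ccccc1 | intermediate
16 | [4-(benzyloxy)-3,5-dimethoxyphenyl]methanol | COc1cc(CO)cc(OC)c1OCc1ccccc1 | intermediate
17 | 2-(benzyloxy)-5-(bromomethyl)-1,3-dimethoxybenzene | COc1cc(CBr)cc(OC)c1OCc1ccccc1 | intermediate
18 | (3R,4R)-3-(4-BnO-3,5-dimethoxybenzyl)-4-[(R)-Ar(hydroxy)methyl]oxolan-2-one | O=C1[C@H](Cc2cc(OC)c(OCc3ccccc3)c(OC)c2)[C@@H]([C@@H](O)c2cc(OC)c(OCc3ccccc3)c(OC)c2)CO1 | intermediate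
19 | (2R,3R)-2-(4-BnO-3,5-dimethoxybenzyl)-3-[(R)-Ar(hydroxy)methyl]butane-1,4-diol | OC[C@H](Cc1cc(OC)c(OCc2ccccc2)c(OC)c1)[C@H](CO)[C@@H](O)c1cc(OC)c(OCc2ccccc2)c(OC)c1 | intermediate
20 | bis-O-benzyl-5,5′-dimethoxylariciresinol | COc1cc(C[C@H]2CO[C@H](c3cc(OC)c(OCc4ccccc4)c(OC)c3)[C@H]2CO)cc(OC)c1OCc1ccccc1 | intermediate
21 | (+)-(7S,8R,8′R)-5,5′-dimethoxylariciresinol | COc1cc(C[C@H]2CO[C@H](c3cc(OC)c(O)c(OC)c3)[C@H]2CO)cc(OC)c1O | target

## Totals

- Total steps: 18 (lactone arm Steps 1–8, benzyl bromide arm Steps 9–14, then Steps 15–18).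
- Longest linear sequence: 12 (Steps 1–8, then 15–18).
- The three steps most likely to fail:
  1. **Step 8, epoxy-acetate lactonisation.** The acetate enolate can lose ketene, give 6-endo products, or be followed by translactonisation.
     - Fallback: conjugate-addition approach. Add the lithiated 1,3-dithiane of aldehyde **15** to 2(5H)-furanone, unmask the ketone, resolve the racemic 4-aroyl lactone by chiral HPLC, and reduce the ketone with NaBH4 (C7 epimers do not matter because Step 17 resets C7). Then feed the resulting lactone into Step 15.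
  2. **Step 17, cation cyclodehydration.** Risks are incomplete 7S selectivity and Friedel–Crafts closure to an aryltetralin.
  3. **Step 15, dianion alkylation.** The free alkoxide may O-alkylate, or the lactone may translactonise.
     - Fallback: change the disconnection to a C7–C8 aldol. Make (R)-4-(arylmethyl)-γ-butyrolactone from aldehyde **15** by Stobbe condensation with diethyl succinate, asymmetric hydrogenation and BH3·SMe2 reduction/lactonisation. Join it to aldehyde **15** by LiHMDS aldol anti to the benzyl group (trans lactone) and reduce with LiAlH4 to the same triol **19**; C7 is reset in Step 17.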